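**Retrosynthetic overview**

- Target 19 comes from all-trans aldehyde ester 17 by aldehyde reduction and hydrogenolysis of the pendant benzyl ether.
- The strategy rests on one feature: the C4 methylene of the tetralin is para to the C7 hydroxyl of ring A, with the C6 methoxyl beside it (a 4-methylguaiacol unit). C4 is therefore taken back to an aryl methyl group, oxidised at an anode to a p-quinone methide, and the C3–C4 bond is closed by C3 of a tethered silyl enol ether (14 to 17).
- This closure forms the only new ring (the saturated carbocycle); ring A and the pendant ring are bought.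
- Precursor 14 comes from aldehyde 12, allyl ester 10 and (R)-3,3-diarylpropanoate 7; C1 is set by rhodium-catalysed asymmetric aryl addition to cinnamate 5.
- Cinnamate 5 comes from creosol 1 by silylation, bromination para to the methoxyl and Heck coupling.

Key step: step 9

Remark: tetralin numbering of the target (C1 aryl-bearing, C2 ester-bearing, C3, C4 methylene, ring A the fused benzene ring) is also used for open-chain intermediates. The facial sense in step 4 follows the accepted model for BINAP–rhodium additions to (E)-enoates and is to be confirmed on 7; (R)-BINAP is used if the opposite sense is found.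

**Route**

Step 1
Reactants: 1 creosol (2-methoxy-4-methylphenol)
Product: 2 tert-butyl(2-methoxy-4-methylphenoxy)dimethylsilane
Conditions: TBSCl, imidazole, DMF, rt
Reagents that add atoms: tert-butyldimethylsilyl chloride, CC(C)(C)[Si](C)(C)Cl
Why: Imidazole-promoted O-silylation of a phenol; the bulky silyl ether stops the hydroxyl from directing the next bromination to its own ortho position.

Step 2
Reactants: 2 tert-butyl(2-methoxy-4-methylphenoxy)dimethylsilane
Product: 3 (5-bromo-2-methoxy-4-methylphenoxy)(tert-butyl)dimethylsilane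
Conditions: NBS, MeCN, 0 °C to rt
Reagents that add atoms: N-bromosuccinimide, O=C1CCC(=O)N1Br
Why: Electrophilic aromatic bromination; the methoxyl directs to its free para position, while the para position of the silyloxy group is blocked by the methyl group and its ortho position is shielded by the silyl group.

Step 3
Reactants: 3 (5-bromo-2-methoxy-4-methylphenoxy)(tert-butyl)dimethylsilane; 4 methyl acrylate
Product: 5 methyl (E)-3-[5-(tert-butyldimethylsilyloxy)-4-methoxy-2-methylphenyl]prop-2-enoate
Conditions: Pd(OAc)2, P(o-tol)3, Et3N, DMF, 100 °C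
Reagents that add atoms: none
Why: Mizoroki–Heck coupling of an aryl bromide with an acrylate; syn insertion and syn β-hydride elimination give the (E)-cinnamate.

Step 4
Reactants: 5 methyl (E)-3-[5-(tert-butyldimethylsilyloxy)-4-methoxy-2-methylphenyl]prop-2-enoate; 6 [4-(benzyloxy)-3-methoxyphenyl]boronic acid
Product: 7 methyl (3R)-3-[4-(benzyloxy)-3-methoxyphenyl]-3-[5-(tert-butyldimethylsilyloxy)-4-methoxy-2-methylphenyl]propanoate
Conditions: [Rh(OH)((S)-BINAP)]2 (3 mol % Rh), excess 6, dioxane/H2O (10:1), 50 °C
Reagents that add atoms: none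
Why: Hayashi–Miyaura rhodium-catalysed asymmetric 1,4-addition; the aryl–rhodium species bearing (S)-BINAP is expected to insert the (E)-enoate on its α-si face, which sets C1 as (R), and the neutral medium spares the aryl silyl ether.

Step 5
Reactants: 7 methyl (3R)-3-[4-(benzyloxy)-3-methoxyphenyl]-3-[5-(tert-butyldimethylsilyloxy)-4-methoxy-2-methylphenyl]propanoate; 8 allyl bromide
Product: 10 methyl 2-{(R)-[4-(benzyloxy)-3-methoxyphenyl][5-(tert-butyldimethylsilyloxy)-4-methoxy-2-methylphenyl]methyl}pent-4-enoate (both C2 epimers), via lithium ester enolate 9 (not isolated)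
Conditions: LDA, THF, −78 °C; then allyl bromide, DMPU, −78 to −20 °C
Reagents that add atoms: none
Why: Ester enolate alkylation (deprotonation at C2, SN2 on allyl bromide); the C2 epimer mixture is acceptable because C2 is equilibrated in step 9, and the doubly benzylic C1–H is far less acidic than the ester α-hydrogen.

Step 6
Reactants: 10 methyl 2-{(R)-[4-(benzyloxy)-3-methoxyphenyl][5-(tert-butyldimethylsilyloxy)-4-methoxy-2-methylphenyl]methyl}pent-4-enoate
Product: 12 methyl 2-{(R)-[4-(benzyloxy)-3-methoxyphenyl][5-(tert-butyldimethylsilyloxy)-4-methoxy-2-methylphenyl]methyl}-4-oxobutanoate (both C2 epimers), via vicinal diol 11 (not isolated)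
Conditions: OsO4 (cat.), NaIO4, 2,6-lutidine, dioxane/H2O (3:1), rt
Reagents that add atoms: osmium tetroxide, O=[Os](=O)(=O)=O; sodium periodate, [Na+].[O-]I(=O)(=O)=O
Why: Lemieux–Johnson oxidative cleavage (osmium-catalysed dihydroxylation, periodate glycol cleavage), chosen over ozonolysis to spare the three electron-rich arenes.

Step 7
Reactants: 12 methyl 2-{(R)-[4-(benzyloxy)-3-methoxyphenyl][5-(tert-butyldimethylsilyloxy)-4-methoxy-2-methylphenyl]methyl}-4-oxobutanoate
Product: 13 methyl 2-{(R)-[4-(benzyloxy)-3-methoxyphenyl][5-(tert-butyldimethylsilyloxy)-4-methoxy-2-methylphenyl]methyl}-4-(triisopropylsilyloxy)but-3-enoate (C2 epimers, E/Z mixture)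
Conditions: TIPSOTf, Et3N, CH2Cl2, 0 °C to rt
Reagents that add atoms: triisopropylsilyl trifluoromethanesulfonate, CC(C)[Si](OS(=O)(=O)C(F)(F)F)(C(C)C)C(C)C
Why: Soft enolisation and O-silylation of an aldehyde; the aldehyde has one enolisable position (C3), so only one regioisomeric enol ether can form and its geometry is immaterial.

Step 8
Reactants: 13 methyl 2-{(R)-[4-(benzyloxy)-3-methoxyphenyl][5-(tert-butyldimethylsilyloxy)-4-methoxy-2-methylphenyl]methyl}-4-(triisopropylsilyloxy)but-3-enoate
Product: 14 methyl 2-{(R)-[4-(benzyloxy)-3-methoxyphenyl](5-hydroxy-4-methoxy-2-methylphenyl)methyl}-4-(triisopropylsilyloxy)but-3-enoate (C2 epimers, E/Z mixture)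
Conditions: Cs2CO3 (0.5 equiv), DMF/H2O (10:1), rt, stopped at full conversion of 13
Reagents that add atoms: none
Why: Base-mediated cleavage of an aryl silyl ether; phenoxide is a much better leaving group on silicon than an aldehyde enolate and the tert-butyldimethylsilyl group is less hindered than triisopropylsilyl, so the aryl ether should be cleaved first.

Step 9
Reactants: 14 methyl 2-{(R)-[4-(benzyloxy)-3-methoxyphenyl](5-hydroxy-4-methoxy-2-methylphenyl)methyl}-4-(triisopropylsilyloxy)but-3-enoate
Product: 17 methyl (1R,2S,3S)-1-[4-(benzyloxy)-3-methoxyphenyl]-3-formyl-7-hydroxy-6-methoxy-1,2,3,4-tetrahydronaphthalene-2-carboxylate, via p-quinone methide 15 (not isolated), via unequilibrated cyclised aldehyde mixture 16 (not isolated)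
Conditions: undivided cell, graphite anode, Pt cathode, constant current (about 2.1 F/mol), 2,6-lutidine, Bu4NClO4, CH2Cl2/HFIP (4:1), 3 mM, 0 °C; then evaporate, NaOMe, MeOH, rt, AcOH quench
Reagents that add atoms: none
Why: Proposed new method: loss of two electrons and two protons from the ring-A phenol (phenol to phenoxyl radical to phenoxonium ion, then removal of a proton from the para methyl group by 2,6-lutidine) should give p-quinone methide 15 with C4 as its exocyclic carbon, and C3 of the tethered silyl enol ether then adds to C4 in a 1,6-addition that rearomatises ring A and, after silyl transfer to the medium, leaves the C3 aldehyde; the closest known reaction types are the anodic oxidation of 4-alkyl-2-methoxyphenols to p-quinone methides and the Mukaiyama-type 1,6-addition of silyl enol ethers to p-quinone methides, which have not been joined in one electrolysis. The carbocycle closes 6-endo-trig with respect to the C4=C4a bond of the quinone methide (exo with respect to the enol ether double bond). C3 is created here and C2 arrives as a mixture, so 16 is a mixture at both centres; sodium methoxide then reversibly enolises the aldehyde (C3) and the ester (C2) and should drain every isomer into the all-equatorial 1,2-trans-2,3-trans arrangement dictated by the fixed C1 aryl group, whose C1–H is not acidic under these conditions. The step needs oxidation at ring A only: a free guaiacol-type phenol in the presence of lutidine is expected to be oxidised several hundred millivolts below the benzylated pendant ring and the silyl enol ether, and the charge is limited to about 2 F per mole. It also needs bond formation at C4 and not at a ring carbon: the ring positions of the phenoxonium ion within reach of C3 (C4a and C8) could only be attacked through strained 5-endo closures, so proton loss from the methyl group should win, while high dilution disfavours phenol–phenol coupling.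

Step 10
Reactants: 17 methyl (1R,2S,3S)-1-[4-(benzyloxy)-3-methoxyphenyl]-3-formyl-7-hydroxy-6-methoxy-1,2,3,4-tetrahydronaphthalene-2-carboxylate
Product: 18 methyl (1R,2S,3S)-1-[4-(benzyloxy)-3-methoxyphenyl]-7-hydroxy-3-(hydroxymethyl)-6-methoxy-1,2,3,4-tetrahydronaphthalene-2-carboxylate
Conditions: NaBH4, MeOH/THF, −20 to 0 °C; aq. NH4Cl
Reagents that add atoms: none
Why: Chemoselective sodium borohydride reduction of an aldehyde beside a methyl ester; low temperature and a buffered quench should avoid C3 epimerisation and lactonisation onto the C2 ester.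

Step 11
Reactants: 18 methyl (1R,2S,3S)-1-[4-(benzyloxy)-3-methoxyphenyl]-7-hydroxy-3-(hydroxymethyl)-6-methoxy-1,2,3,4-tetrahydronaphthalene-2-carboxylate
Product: 19 methyl (1R,2S,3S)-7-hydroxy-1-(4-hydroxy-3-methoxyphenyl)-3-(hydroxymethyl)-6-methoxy-1,2,3,4-tetrahydronaphthalene-2-carboxylate (target)
Conditions: H2 (1 atm), 10% Pd/C, EtOAc/MeOH, rt
Reagents that add atoms: none
Why: Catalytic hydrogenolysis of a benzyl aryl ether; C1 carries no heteroatom and nothing else is reducible, so the three stereocentres are untouched.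

**Compound list**

1 | creosol (2-methoxy-4-methylphenol) | Cc1ccc(O)c(OC)c1 | starting material
2 | tert-butyl(2-methoxy-4-methylphenoxy)dimethylsilane | Cc1ccc(O[Si](C)(C)C(C)(C)C)c(OC)c1 | intermediate
3 | (5-bromo-2-methoxy-4-methylphenoxy)(tert-butyl)dimethylsilane | Cc1cc(OC)c(O[Si](C)(C)C(C)(C)C)cc1Br | intermediate
4 | methyl acrylate | C=CC(=O)OC | starting material
5 | methyl (E)-3-[5-(tert-butyldimethylsilyloxy)-4-methoxy-2-methylphenyl]prop-2-enoate | COC(=O)/C=C/c1cc(O[Si](C)(C)C(C)(C)C)c(OC)cc1C | intermediate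
6 | [4-(benzyloxy)-3-methoxyphenyl]boronic acid | COc1cc(B(O)O)ccc1OCc1ccccc1 | starting material
7 | methyl (3R)-3-[4-(benzyloxy)-3-methoxyphenyl]-3-[5-(tert-butyldimethylsilyloxy)-4-methoxy-2-methylphenyl]propanoate | COC(=O)C[C@H](c1ccc(OCc2ccccc2)c(OC)c1)c1cc(O[Si](C)(C)C(C)(C)C)c(OC)cc1C | intermediate
8 | allyl bromide | C=CCBr | starting material
9 | lithium (3R)-3-[4-(benzyloxy)-3-methoxyphenyl]-3-[5-(tert-butyldimethylsilyloxy)-4-methoxy-2-methylphenyl]-1-methoxyprop-1-en-1-olate | COC(O[Li])=C[C@H](c1ccc(OCc2ccccc2)c(OC)c1)c1cc(O[Si](C)(C)C(C)(C)C)c(OC)cc1C | intermediate (not isolated)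
10 | methyl 2-{(R)-[4-(benzyloxy)-3-methoxyphenyl][5-(tert-butyldimethylsilyloxy)-4-methoxy-2-methylphenyl]methyl}pent-4-enoate (C2 epimers) | COC(=O)C(CC=C)[C@H](c1ccc(OCc2ccccc2)c(OC)c1)c1cc(O[Si](C)(C)C(C)(C)C)c(OC)cc1C | intermediate
11 | methyl 2-{(R)-[4-(benzyloxy)-3-methoxyphenyl][5-(tert-butyldimethylsilyloxy)-4-methoxy-2-methylphenyl]methyl}-4,5-dihydroxypentanoate (diastereomer mixture) | COC(=O)C(CC(O)CO)[C@H](c1ccc(OCc2ccccc2)c(OC)c1)c1cc(O[Si](C)(C)C(C)(C)C)c(OC)cc1C | intermediate (not isolated)
12 | methyl 2-{(R)-[4-(benzyloxy)-3-methoxyphenyl][5-(tert-butyldimethylsilyloxy)-4-methoxy-2-methylphenyl]methyl}-4-oxobutanoate (C2 epimers) | COC(=O)C(CC=O)[C@H](c1ccc(OCc2ccccc2)c(OC)c1)c1cc(O[Si](C)(C)C(C)(C)C)c(OC)cc1C | intermediate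
13 | methyl 2-{(R)-[4-(benzyloxy)-3-methoxyphenyl][5-(tert-butyldimethylsilyloxy)-4-methoxy-2-methylphenyl]methyl}-4-(triisopropylsilyloxy)but-3-enoate (C2 epimers, E/Z) | COC(=O)C(C=CO[Si](C(C)C)(C(C)C)C(C)C)[C@H](c1ccc(OCc2ccccc2)c(OC)c1)c1cc(O[Si](C)(C)C(C)(C)C)c(OC)cc1C | intermediate
14 | methyl 2-{(R)-[4-(benzyloxy)-3-methoxyphenyl](5-hydroxy-4-methoxy-2-methylphenyl)methyl}-4-(triisopropylsilyloxy)but-3-enoate (C2 epimers, E/Z) | COC(=O)C(C=CO[Si](C(C)C)(C(C)C)C(C)C)[C@H](c1ccc(OCc2ccccc2)c(OC)c1)c1cc(O)c(OC)cc1C | intermediate (key-step precursor)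
15 | methyl 2-{(R)-[4-(benzyloxy)-3-methoxyphenyl](4-methoxy-6-methylidene-3-oxocyclohexa-1,4-dien-1-yl)methyl}-4-(triisopropylsilyloxy)but-3-enoate | COC(=O)C(C=CO[Si](C(C)C)(C(C)C)C(C)C)[C@H](c1ccc(OCc2ccccc2)c(OC)c1)C1=CC(=O)C(OC)=CC1=C | intermediate (not isolated)
16 | methyl (1R)-1-[4-(benzyloxy)-3-methoxyphenyl]-3-formyl-7-hydroxy-6-methoxy-1,2,3,4-tetrahydronaphthalene-2-carboxylate (mixture at C2 and C3) | COC(=O)C1C(C=O)Cc2cc(OC)c(O)cc2[C@H]1c1ccc(OCc3ccccc3)c(OC)c1 | intermediate (not isolated)
17 | methyl (1R,2S,3S)-1-[4-(benzyloxy)-3-methoxyphenyl]-3-formyl-7-hydroxy-6-methoxy-1,2,3,4-tetrahydronaphthalene-2-carboxylate | COC(=O)[C@@H]1[C@@H](C=O)Cc2cc(OC)c(O)cc2[C@H]1c1ccc(OCc3ccccc3)c(OC)c1 | intermediate (key-step product)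
18 | methyl (1R,2S,3S)-1-[4-(benzyloxy)-3-methoxyphenyl]-7-hydroxy-3-(hydroxymethyl)-6-methoxy-1,2,3,4-tetrahydronaphthalene-2-carboxylate | COC(=O)[C@@H]1[C@@H](CO)Cc2cc(OC)c(O)cc2[C@H]1c1ccc(OCc3ccccc3)c(OC)c1 | intermediate
19 | methyl (1R,2S,3S)-7-hydroxy-1-(4-hydroxy-3-methoxyphenyl)-3-(hydroxymethyl)-6-methoxy-1,2,3,4-tetrahydronaphthalene-2-carboxylate | COC(=O)[C@@H]1[C@@H](CO)Cc2cc(OC)c(O)cc2[C@H]1c1ccc(O)c(OC)c1 | target

**Step count and risks**

Total step count: 11. Longest linear sequence: 11 steps (creosol 1 to target 19).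

Steps most likely to fail:

1. Step 9 (anodic quinone methide cyclisation).
   - What may go wrong: phenoxyl radicals may couple with each other before the second electron and the methyl proton are lost. The enol ether may be protodesilylated in the protic medium before the C–C bond forms. The product, again a 4-alkylguaiacol, may be oxidised further once it accumulates. Oxidation may also spill over to the pendant ring or the enol ether.
   - Fallback (sets out from 12, returns at 17): the aryl silyl ether of 12 is cleaved with HF·pyridine in THF to give the phenol aldehyde methyl 2-{(R)-[4-(benzyloxy)-3-methoxyphenyl](5-hydroxy-4-methoxy-2-methylphenyl)methyl}-4-oxobutanoate F1. DDQ (about one equivalent) in MeOH/CH2Cl2 at 0 °C then performs the known benzylic methoxylation of a p-alkylphenol (quinone methide formation and capture by methanol, here as a separate stage with an isolable product). This gives the benzylic methyl ether methyl 2-{(R)-[4-(benzyloxy)-3-methoxyphenyl][5-hydroxy-4-methoxy-2-(methoxymethyl)phenyl]methyl}-4-oxobutanoate F2. Pyrrolidine and benzoic acid in toluene at 60 °C convert the aldehyde into its enamine and ionise the p-hydroxybenzyl ether back to the quinone methide. Intramolecular enamine 1,6-addition (amine-catalysed α-alkylation of an aldehyde by a p-quinone methide) and hydrolysis give 16, which NaOMe in MeOH equilibrates to 17 as in step 9.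

2. Step 8 (selective phenol desilylation).
   - What may go wrong: the triisopropylsilyl enol ether may be hydrolysed alongside the aryl silyl ether, or cleavage of the aryl ether may stall before completion.
   - Fallback (sets out from 10, returns at 14): the phenol protecting group is exchanged for an acetate that an amine can remove. TBAF in THF at 0 °C gives the phenol methyl 2-{(R)-[4-(benzyloxy)-3-methoxyphenyl](5-hydroxy-4-methoxy-2-methylphenyl)methyl}pent-4-enoate F3. Ac2O, pyridine and DMAP give the aryl acetate methyl 2-{(R)-[5-(acetyloxy)-4-methoxy-2-methylphenyl][4-(benzyloxy)-3-methoxyphenyl]methyl}pent-4-enoate F4. Oxidative cleavage as in step 6 gives methyl 2-{(R)-[5-(acetyloxy)-4-methoxy-2-methylphenyl][4-(benzyloxy)-3-methoxyphenyl]methyl}-4-oxobutanoate F5. Enol silylation as in step 7 gives methyl 2-{(R)-[5-(acetyloxy)-4-methoxy-2-methylphenyl][4-(benzyloxy)-3-methoxyphenyl]methyl}-4-(triisopropylsilyloxy)but-3-enoate F6. Aminolysis of the aryl acetate with pyrrolidine in CH2Cl2 at 0 °C, which touches neither the silyl enol ether nor the methyl ester, gives 14.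

3. Step 4 (asymmetric aryl addition).
   - What may go wrong: insertion of the ortho-substituted, electron-rich cinnamate into the aryl–rhodium bond may be slow, so that protodeboronation of the electron-rich boronic acid outruns addition. Facial selectivity may also be insufficient.
   - Fallback (sets out from 3, returns at 7): the roles of the two aryl groups are exchanged. Bromine–lithium exchange on 3 (n-BuLi, THF, −78 °C), trapping with B(OiPr)3 and mild aqueous hydrolysis give [5-(tert-butyldimethylsilyloxy)-4-methoxy-2-methylphenyl]boronic acid F7. The unhindered acceptor methyl (E)-3-[4-(benzyloxy)-3-methoxyphenyl]prop-2-enoate F8 is made by Wittig olefination of commercial 4-(benzyloxy)-3-methoxybenzaldehyde (O=Cc1ccc(OCc2ccccc2)c(OC)c1) with methyl (triphenylphosphoranylidene)acetate in toluene at 80 °C. Addition of F7 to F8 with [Rh(OH)((R)-BINAP)]2 in dioxane/H2O gives 7; the antipodal ligand is needed because the incoming and resident aryl groups have changed places.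

**Further compounds**

F1 | step 9 | methyl 2-{(R)-[4-(benzyloxy)-3-methoxyphenyl](5-hydroxy-4-methoxy-2-methylphenyl)methyl}-4-oxobutanoate (C2 epimers) | COC(=O)C(CC=O)[C@H](c1ccc(OCc2ccccc2)c(OC)c1)c1cc(O)c(OC)cc1C
F2 | step 9 | methyl 2-{(R)-[4-(benzyloxy)-3-methoxyphenyl][5-hydroxy-4-methoxy-2-(methoxymethyl)phenyl]methyl}-4-oxobutanoate (C2 epimers) | COC(=O)C(CC=O)[C@H](c1ccc(OCc2ccccc2)c(OC)c1)c1cc(O)c(OC)cc1COC
F3 | step 8 | methyl 2-{(R)-[4-(benzyloxy)-3-methoxyphenyl](5-hydroxy-4-methoxy-2-methylphenyl)methyl}pent-4-enoate (C2 epimers) | COC(=O)C(CC=C)[C@H](c1ccc(OCc2ccccc2)c(OC)c1)c1cc(O)c(OC)cc1C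
F4 | step 8 | methyl 2-{(R)-[5-(acetyloxy)-4-methoxy-2-methylphenyl][4-(benzyloxy)-3-methoxyphenyl]methyl}pent-4-enoate (C2 epimers) | COC(=O)C(CC=C)[C@H](c1ccc(OCc2ccccc2)c(OC)c1)c1cc(OC(C)=O)c(OC)cc1C
F5 | step 8 | methyl 2-{(R)-[5-(acetyloxy)-4-methoxy-2-methylphenyl][4-(benzyloxy)-3-methoxyphenyl]methyl}-4-oxobutanoate (C2 epimers) | COC(=O)C(CC=O)[C@H](c1ccc(OCc2ccccc2)c(OC)c1)c1cc(OC(C)=O)c(OC)cc1C
F6 | step 8 | methyl 2-{(R)-[5-(acetyloxy)-4-methoxy-2-methylphenyl][4-(benzyloxy)-3-methoxyphenyl]methyl}-4-(triisopropylsilyloxy)but-3-enoate (C2 epimers, E/Z) | COC(=O)C(C=CO[Si](C(C)C)(C(C)C)C(C)C)[C@H](c1ccc(OCc2ccccc2)c(OC)c1)c1cc(OC(C)=O)c(OC)cc1C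
F7 | step 4 | [5-(tert-butyldimethylsilyloxy)-4-methoxy-2-methylphenyl]boronic acid | Cc1cc(OC)c(O[Si](C)(C)C(C)(C)C)cc1B(O)O
F8 | step 4 | methyl (E)-3-[4-(benzyloxy)-3-methoxyphenyl]prop-2-enoate | COC(=O)/C=C/c1ccc(OCc2ccccc2)c(OC)c1
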